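**Plan**

- Retrosynthesis: the six O–CH3 bonds are cut first (global demethylation of a hexamethyl ether), then the C7–C(=O) bond of the 3-arylpropanoyl chain (Friedel–Crafts), then the C2–aryl bond (C–H arylation). Last, the furan ring is opened through C2–C3, C3–C3a and O1–C2, which leads back to a salicylaldehyde and an aryl diazomethyl ketone.
- Enabling feature: C3 of the furan carries the aroyl carbonyl and is bonded to C3a of the 4,6-dioxygenated benzo ring (ring A), whose C7a bears O1. C3 can therefore be the diazo carbon of the ketone, inserted between the ipso carbon and the formyl carbon (future C2) of 2-hydroxy-4,6-dimethoxybenzaldehyde, whose electron-rich ring migrates readily.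
- Forward order: ring A is bought as the salicylaldehyde; the furan ring is closed on it in step 2; the 4-methoxyphenyl ring is joined at C2 (step 3), the side chain at C7 (step 5), and the methyl ethers are removed (step 6).
- Stereochemistry: the target has no stereocentre and no stereogenic double bond; the two stereocentres of the transient lactol vanish on aromatisation.

Key step: step 2

Assumption: 2,4-dimethoxybenzoyl chloride, 2-hydroxy-4,6-dimethoxybenzaldehyde, 4-bromoanisole and 3-(4-methoxyphenyl)propanoic acid are taken as commercial, and all six phenols are carried as methyl ethers.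

**Route**

Step 1
Reactants: 1 2,4-dimethoxybenzoyl chloride
Product: 2 2-diazo-1-(2,4-dimethoxyphenyl)ethan-1-one
Conditions: TMSCHN2 (2 M in hexanes, 2.0 equiv), MeCN/THF 1:1, 0 °C → rt; evaporation, SiO2
Reagents that add atoms: trimethylsilyldiazomethane, C[Si](C)(C)C=[N+]=[N-]
Why: C-acylation of trimethylsilyldiazomethane by the aroyl chloride with loss of the silyl group as Me3SiCl is the standard diazomethane-free (Arndt–Eistert-type) route to aryl diazomethyl ketones, and the aryl methyl ethers are inert to it.

Step 2
Reactants: 2 2-diazo-1-(2,4-dimethoxyphenyl)ethan-1-one, 3 2-hydroxy-4,6-dimethoxybenzaldehyde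
Product: 6 (2,4-dimethoxyphenyl)(4,6-dimethoxy-1-benzofuran-3-yl)methanone, via aryl-shifted keto aldehyde 4 (not isolated), via lactol 5 (not isolated)
Conditions: HBF4·OEt2 (10 mol %), CH2Cl2, rt, 2 (1.5 equiv) added slowly; then AcOH, 80 °C
Reagents that add atoms: none
Why: Proposed new method: the diazo carbon of 2 should add to the HBF4-activated formyl group of 3, and the resulting β-hydroxy diazonium ion should lose N2 with a semipinacol-type 1,2-shift of the 2-hydroxy-4,6-dimethoxyphenyl ring from the carbinol carbon to the former diazo carbon (new C3–C3a and C2–C3 bonds), giving keto aldehyde 4. The closest known reaction type is the HBF4·OEt2-catalysed reaction of salicylaldehydes with ethyl diazoacetate, which gives 3-ethoxycarbonylbenzofurans by the same aryl shift, lactol closure and acid dehydration; Lewis-acid coupling of aldehydes with α-diazo ketones is also known but proceeds by hydride shift, so the aryl-shift variant with an aryl diazomethyl ketone is the untested element. The furan ring closes by 5-exo-trig addition of the phenol oxygen to the formyl carbon (O1–C2, lactol 5), and warm AcOH then removes water to aromatise it. No stereocentre has to be set, since the two of 5 are destroyed on dehydration. The step needs aryl rather than hydride migration and closure on the formyl rather than the ketone carbonyl: the first is secured by π-participation of the 2,4,6-trioxygenated ring, which should also outrun capture of the diazonium carbon by the ortho-methoxy group of the aroyl ring, and the second by the aldehyde being far more electrophilic and less hindered than the donor-substituted, ortho-substituted aryl ketone. AcOH replaces the concentrated H2SO4 of the ester precedent to avoid sulfonation of the phloroglucinol-type ring and acid-driven reclosure on the ketone, and slow addition of 2 keeps its concentration low against acid decomposition.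

Step 3
Reactants: 6 (2,4-dimethoxyphenyl)(4,6-dimethoxy-1-benzofuran-3-yl)methanone, 7 1-bromo-4-methoxybenzene (4-bromoanisole)
Product: 8 (2,4-dimethoxyphenyl)[4,6-dimethoxy-2-(4-methoxyphenyl)-1-benzofuran-3-yl]methanone
Conditions: Pd(OAc)2 (5 mol %), PCy3·HBF4 (10 mol %), PivOH (30 mol %), K2CO3 (2 equiv), DMA, 110 °C
Reagents that add atoms: none
Why: Carboxylate-assisted direct arylation (concerted metalation–deprotonation at divalent palladium after oxidative addition of 7 to zerovalent palladium) is well established for the C2–H bond of benzofurans, and here C2–H is the only furan C–H and is acidified by the adjacent 3-aroyl group.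

Step 4
Reactants: 9 3-(4-methoxyphenyl)propanoic acid
Product: 10 3-(4-methoxyphenyl)propanoyl chloride
Conditions: (COCl)2 (1.3 equiv), DMF (cat.), CH2Cl2, 0 °C → rt; evaporation
Reagents that add atoms: oxalyl chloride, O=C(Cl)C(=O)Cl
Why: Oxalyl chloride with catalytic DMF converts carboxylic acids to acid chlorides through the chloroiminium (Vilsmeier-type) activator under conditions that leave the anisole ring untouched.

Step 5
Reactants: 8 (2,4-dimethoxyphenyl)[4,6-dimethoxy-2-(4-methoxyphenyl)-1-benzofuran-3-yl]methanone, 10 3-(4-methoxyphenyl)propanoyl chloride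
Product: 11 1-[3-(2,4-dimethoxybenzoyl)-4,6-dimethoxy-2-(4-methoxyphenyl)-1-benzofuran-7-yl]-3-(4-methoxyphenyl)propan-1-one
Conditions: AlCl3 (2.5 equiv), 10 (1.5 equiv), CH2Cl2, 0 °C; aqueous HCl work-up
Reagents that add atoms: none
Why: Friedel–Crafts acylation should occur at C7, the most nucleophilic free position of 8 (ortho to 6-OMe and O1, para to 4-OMe), because C5 is buttressed by two methoxy groups, the 2,4-dimethoxybenzoyl ring is deactivated by its AlCl3-complexed carbonyl and the anisyl ring is only anisole-like.

Step 6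
Reactants: 11 1-[3-(2,4-dimethoxybenzoyl)-4,6-dimethoxy-2-(4-methoxyphenyl)-1-benzofuran-7-yl]-3-(4-methoxyphenyl)propan-1-one
Product: 12 1-[3-(2,4-dihydroxybenzoyl)-4,6-dihydroxy-2-(4-hydroxyphenyl)-1-benzofuran-7-yl]-3-(4-hydroxyphenyl)propan-1-one
Conditions: BBr3 (12 equiv), CH2Cl2, −78 °C → rt; then H2O, 0 °C
Reagents that add atoms: none
Why: BBr3 cleaves aryl methyl ethers by O–B complexation and bromide attack on the methyl carbon (standard global O-demethylation), while the two ketones, the furan and the carbon framework are inert and the ethers ortho to a carbonyl are further activated by chelation.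

**Compound list**

1 | 2,4-dimethoxybenzoyl chloride | COc1ccc(C(Cl)=O)c(OC)c1 | starting material
2 | 2-diazo-1-(2,4-dimethoxyphenyl)ethan-1-one | COc1ccc(C(=O)C=[N+]=[N-])c(OC)c1 | intermediate
3 | 2-hydroxy-4,6-dimethoxybenzaldehyde | COc1cc(O)c(C=O)c(OC)c1 | starting material
4 | 3-(2,4-dimethoxyphenyl)-2-(2-hydroxy-4,6-dimethoxyphenyl)-3-oxopropanal (racemic, in equilibrium with its enol) | O=CC(c1c(O)cc(OC)cc1OC)C(=O)c1ccc(OC)cc1OC | intermediate (not isolated)
5 | (2,4-dimethoxyphenyl)(2-hydroxy-4,6-dimethoxy-2,3-dihydro-1-benzofuran-3-yl)methanone (racemic mixture of diastereomers) | COc1ccc(C(=O)C2C(O)Oc3cc(OC)cc(OC)c32)c(OC)c1 | intermediate (not isolated)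
6 | (2,4-dimethoxyphenyl)(4,6-dimethoxy-1-benzofuran-3-yl)methanone | COc1ccc(C(=O)c2coc3cc(OC)cc(OC)c23)c(OC)c1 | intermediate
7 | 1-bromo-4-methoxybenzene (4-bromoanisole) | COc1ccc(Br)cc1 | starting material
8 | (2,4-dimethoxyphenyl)[4,6-dimethoxy-2-(4-methoxyphenyl)-1-benzofuran-3-yl]methanone | COc1ccc(C(=O)c2c(-c3ccc(OC)cc3)oc3cc(OC)cc(OC)c23)c(OC)c1 | intermediate
9 | 3-(4-methoxyphenyl)propanoic acid | COc1ccc(CCC(O)=O)cc1 | starting material
10 | 3-(4-methoxyphenyl)propanoyl chloride | COc1ccc(CCC(Cl)=O)cc1 | intermediate
11 | 1-[3-(2,4-dimethoxybenzoyl)-4,6-dimethoxy-2-(4-methoxyphenyl)-1-benzofuran-7-yl]-3-(4-methoxyphenyl)propan-1-one | COc1ccc(CCC(=O)c2c(OC)cc(OC)c3c(C(=O)c4ccc(OC)cc4OC)c(-c4ccc(OC)cc4)oc23)cc1 | intermediate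
12 | 1-[3-(2,4-dihydroxybenzoyl)-4,6-dihydroxy-2-(4-hydroxyphenyl)-1-benzofuran-7-yl]-3-(4-hydroxyphenyl)propan-1-one | O=C(CCc1ccc(O)cc1)c1c(O)cc(O)c2c(C(=O)c3ccc(O)cc3O)c(-c3ccc(O)cc3)oc12 | target

**Count**

Total steps: 6. Longest linear sequence: 5 (steps 1, 2, 3, 5, 6); step 4 is a one-step side branch.

**Steps most likely to fail**

1. Step 2 (carries the new-method label).
   - What may go wrong: acid-triggered loss of the diazoketone before C–C bond formation (protonation at the diazo carbon, then capture of the diazonium carbon by the neighbouring 2-methoxy oxygen or by the phenol); hydride instead of aryl migration; or reclosure on the ketone carbonyl during dehydration.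
   - Fallback (known chemistry: oxidative 1,2-aryl shift of a chalcone), setting out from 3 and returning at 6. Compound 3 is protected with MOMCl/iPr2NEt in CH2Cl2 to give 2,4-dimethoxy-6-(methoxymethoxy)benzaldehyde F1. Claisen–Schmidt condensation of this with 2',4'-dimethoxyacetophenone (KOH, EtOH, rt) should give the chalcone (E)-1-(2,4-dimethoxyphenyl)-3-[2,4-dimethoxy-6-(methoxymethoxy)phenyl]prop-2-en-1-one F2. The trivalent-iodine oxidant PhI(OH)OTs in MeOH should then shift the trioxygenated ring from the β- to the α-carbon and give the keto acetal 1-(2,4-dimethoxyphenyl)-2-[2,4-dimethoxy-6-(methoxymethoxy)phenyl]-3,3-dimethoxypropan-1-one F3. Catalytic p-TsOH in MeOH removes the MOM group and closes the cyclic acetal (2,4-dimethoxyphenyl)(2,4,6-trimethoxy-2,3-dihydro-1-benzofuran-3-yl)methanone F4. K2CO3 in THF (or warm AcOH) eliminates methanol to give 6.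

2. Step 5.
   - What may go wrong: acylation at a ring position other than C7, or stalling because AlCl3 bound to the C3 ketone deactivates the benzofuran; both may be accompanied by self-acylation of 10 and Lewis-acid loss of methyl groups ortho to carbonyls.
   - Fallback, from 8 back to 11. Vilsmeier–Haack formylation (POCl3, DMF, 0 → 60 °C, aqueous NaOAc work-up) is a milder and more position-selective electrophilic substitution that does not touch anisole-type rings, and should give 3-(2,4-dimethoxybenzoyl)-4,6-dimethoxy-2-(4-methoxyphenyl)-1-benzofuran-7-carbaldehyde F5. Addition of 2-(4-methoxyphenyl)ethylmagnesium bromide (THF, −78 °C) to the aldehyde, with the hindered and donor-deactivated diaryl ketone spared, should give racemic 1-[3-(2,4-dimethoxybenzoyl)-4,6-dimethoxy-2-(4-methoxyphenyl)-1-benzofuran-7-yl]-3-(4-methoxyphenyl)propan-1-ol F6. Oxidation of this benzylic alcohol with MnO2 in CH2Cl2 gives 11.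

3. Step 3.
   - What may go wrong: slow or incomplete palladation at C2, which is flanked by the twisted aroyl group, with competing reduction or homocoupling of 7.
   - Fallback, from 6 back to 8. Ketone-tolerant directed zincation at C2 with TMPZnCl·LiCl (THF, 25 °C) should give [3-(2,4-dimethoxybenzoyl)-4,6-dimethoxy-1-benzofuran-2-yl]zinc chloride F7. This is coupled in the same flask with 4-iodoanisole under Negishi conditions (Pd(PPh3)4 5 mol %, THF, 50 °C) to give 8.

**Further compounds**

F1 | step 2 | 2,4-dimethoxy-6-(methoxymethoxy)benzaldehyde | COCOc1cc(OC)cc(OC)c1C=O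
F2 | step 2 | (E)-1-(2,4-dimethoxyphenyl)-3-[2,4-dimethoxy-6-(methoxymethoxy)phenyl]prop-2-en-1-one | COCOc1cc(OC)cc(OC)c1/C=C/C(=O)c1ccc(OC)cc1OC
F3 | step 2 | 1-(2,4-dimethoxyphenyl)-2-[2,4-dimethoxy-6-(methoxymethoxy)phenyl]-3,3-dimethoxypropan-1-one | COCOc1cc(OC)cc(OC)c1C(C(OC)OC)C(=O)c1ccc(OC)cc1OC
F4 | step 2 | (2,4-dimethoxyphenyl)(2,4,6-trimethoxy-2,3-dihydro-1-benzofuran-3-yl)methanone | COc1ccc(C(=O)C2C(OC)Oc3cc(OC)cc(OC)c32)c(OC)c1
F5 | step 5 | 3-(2,4-dimethoxybenzoyl)-4,6-dimethoxy-2-(4-methoxyphenyl)-1-benzofuran-7-carbaldehyde | O=Cc1c(OC)cc(OC)c2c(C(=O)c3ccc(OC)cc3OC)c(-c3ccc(OC)cc3)oc12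
F6 | step 5 | 1-[3-(2,4-dimethoxybenzoyl)-4,6-dimethoxy-2-(4-methoxyphenyl)-1-benzofuran-7-yl]-3-(4-methoxyphenyl)propan-1-ol | OC(CCc1ccc(OC)cc1)c1c(OC)cc(OC)c2c(C(=O)c3ccc(OC)cc3OC)c(-c3ccc(OC)cc3)oc12
F7 | step 3 | [3-(2,4-dimethoxybenzoyl)-4,6-dimethoxy-1-benzofuran-2-yl]zinc chloride | COc1ccc(C(=O)c2c([Zn]Cl)oc3cc(OC)cc(OC)c23)c(OC)c1
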